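**Strategy.** The angular C3a methyl is disconnected to a cyclopropane CH2 bridging C3 and C3a. On the six-membered ring this methyl is syn and 1,3-diaxial to the tertiary C7 hydroxyl (O–C7–C7a–C3a), so the zinc alkoxide of hexahydroindene 12 (C3=C3a alkene, C2 dioxolane, 4β silyl ether, H-7a β, C1 unsubstituted) should deliver the carbenoid to the α face and set C3a, and with it the trans ring fusion, in one operation. The cyclopropane then confines enolisation of the unmasked C2 ketone to C1, where the complete side chain is attached by aldol addition, and is finally opened to the methyl group.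

Key step: step 9

Locants: hydrindane C1–C7a, carbinol carbon C8 and cyclohexane C1'–C6' (C1' carbinol, C4' bromide, C5' CMe2) as in the target. β is the face of H-7a; α is the face of the C7 hydroxyl and the angular methyl.

Design notes:
- A C3=C3a precursor with 7α-OH, 4β-oxygen and 7aβ-H is stereochemically consistent with the target. The 4β (axial) oxygen is required so that inversion gives the equatorial 4α-bromide.
- The same silyl ether on C2 and C4 would leave two oxygens that cannot be told apart after the key step. C2 is therefore carried as a dioxolane, which has no facial bias of its own.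
- The dioxolane returns a ketone conjugated to the cyclopropane, so the methyl is released by electron transfer under stereoelectronic control, not by hydrogenolysis of an unactivated ring.
- C1 carries no ester. C8 arrives with the side chain, and the C2 ketone later lets the C8 hydroxyl set C2.

Assumption: ketal ketone 17 is bought; otherwise it is one step from the monoketal of cyclohexane-1,4-dione (NaH, MeI).

**Hydrindane core**

Step 1
Reactants: 1 (R)-linalool
Product: 3 lactol (5R)-5-ethenyl-5-methyloxolan-2-ol (both anomers), via secondary ozonide 2 (not isolated)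
Conditions: O3 (1.0 equiv, Sudan Red 7B end point), CH2Cl2, −78 °C; then Me2S, −78 °C → rt
Reagents that add atoms: ozone, [O-][O+]=O
Why: Chemoselective ozonolysis: the electron-rich trisubstituted alkene reacts far faster than the vinyl group, reductive work-up gives the γ-hydroxy aldehyde, which closes to the lactol, and the tertiary carbinol (later C7, R) is not touched.

Step 2
Reactants: 3 lactol; 4 ethynyl(trimethyl)silane
Product: 5 (3R,6RS)-3-methyl-8-(trimethylsilyl)oct-1-en-7-yne-3,6-diol
Conditions: 4 (3 equiv), n-BuLi (3 equiv), THF, −78 °C; then 3, −78 → 0 °C; NH4Cl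
Reagents that add atoms: ethynyl(trimethyl)silane (compound 4), C#C[Si](C)(C)C
Why: Acetylide 1,2-addition to the open hydroxy-aldehyde form of the lactol; the new carbinol is allowed to form as both epimers because it is oxidised in the next step.

Step 3
Reactants: 5 diol (C6 epimers)
Product: 6 (6R)-6-hydroxy-6-methyl-1-(trimethylsilyl)oct-7-en-1-yn-3-one
Conditions: MnO2 (15 equiv), CH2Cl2, rt
Reagents that add atoms: none
Why: Manganese dioxide oxidation is selective for the activated (propargylic) secondary alcohol, and the tertiary allylic alcohol cannot be oxidised.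

Step 4
Reactants: 6 ynone
Product: 7 (3R,6R)-3-methyl-8-(trimethylsilyl)oct-1-en-7-yne-3,6-diol
Conditions: Ru[(R,R)-TsDPEN](p-cymene) (2 mol%), i-PrOH, rt
Reagents that add atoms: none
Why: Noyori asymmetric transfer hydrogenation of an alkynyl ketone: hydride is delivered under catalyst control and the (R,R) ligand should give the (6R)-propargylic alcohol (later C4 with oxygen β); the distant tertiary carbinol has no influence.

Step 5
Reactants: 7 silylalkyne diol
Product: 8 (3R,6R)-3-methyloct-1-en-7-yne-3,6-diol
Conditions: K2CO3 (cat.), MeOH, rt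
Reagents that add atoms: none
Why: Base-mediated methanolysis (protodesilylation) of the C(sp)–Si bond; no stereocentre is involved.

Step 6
Reactants: 8 enyne diol
Product: 9 (3R,6R)-6-[tert-butyl(dimethyl)silyl]oxy-3-methyloct-1-en-7-yn-3-ol
Conditions: TBSCl (1.1 equiv), imidazole, DMF, 0 °C → rt
Reagents that add atoms: tert-butyldimethylsilyl chloride, CC(C)(C)[Si](C)(C)Cl
Why: Silylation with silyl chloride and imidazole is selective for the secondary propargylic hydroxyl; the tertiary alcohol is too hindered and stays free.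

Step 7
Reactants: 9 1,7-enyne
Product: 10 enone (4R,7R,7aS)-4-[tert-butyl(dimethyl)silyl]oxy-7-hydroxy-7-methyl-1,4,5,6,7,7a-hexahydro-2H-inden-2-one
Conditions: Co2(CO)8 (10 mol%), tetramethylthiourea (60 mol%), CO (1 atm), benzene, 70 °C
Reagents that add atoms: carbon monoxide, [C-]#[O+]
Why: Intramolecular Pauson–Khand [2+2+1] reaction of a 1,7-enyne: C7a is set in the alkene insertion, where a chair-like tether with the C7 methyl equatorial (free hydroxyl axial) and the propargylic silyl ether pseudo-axial, away from the cobalt-bound alkyne, should place H-7a anti to the C7 hydroxyl and syn to the C4 oxygen; any C7a epimer is removed here.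

Step 8
Reactants: 10 enone
Product: 12 key-step precursor (C2 ethylene ketal of 10 with free 7α-hydroxyl), via C7 trimethylsilyl ether 11 (not isolated)
Conditions: (TMSOCH2)2 (3 equiv), TMSOTf (5 mol%), CH2Cl2, −78 → −20 °C; pyridine; then K2CO3, MeOH, 0 °C
Reagents that add atoms: 1,2-bis(trimethylsilyloxy)ethane, C[Si](C)(C)OCCO[Si](C)(C)C
Why: Noyori ketalisation under aprotic conditions at low temperature forms the dioxolane without moving the C3=C3a double bond out of place or epimerising C7a; the tertiary alcohol is silylated in passing and freed again by methanolysis.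

Step 9
Reactants: 12 dioxolane precursor; 13 diiodomethane
Product: 15 cyclopropane (CH2 bridging C3 and C3a on the α face; ketal and 4β-OTBS unchanged), via iodomethylzinc alkoxide 14 (not isolated)
Conditions: Et2Zn (4 equiv), CH2I2 (8 equiv), CH2Cl2, 0 °C → rt; NH4Cl
Reagents that add atoms: diiodomethane (compound 13), ICI
Why: Diethylzinc turns the C7 hydroxyl into an ethylzinc alkoxide that exchanges with CH2I2 to the alkoxide-bound carbenoid 14, and this transfers CH2 to C3=C3a through a concerted butterfly transition state that forms C3a–CH2 and C3–CH2 together (Simmons–Smith reaction, Furukawa variant). The closest known reaction type is the hydroxyl-directed cyclopropanation of cyclic homoallylic and allylic alcohols, and enone dioxolanes are established substrates for zinc carbenoids. The three-membered ring is closed in one suprafacial [2+1] addition of a single carbon to one alkene face, so its fusion to the five-membered ring is necessarily cis. C3a is controlled by delivery from the axial C7 oxygen, which lies 1,3-syn-axial to the α lobe at C3a on the chair-like six-membered ring, and C3 follows from the suprafacial addition. The step needs α-face selectivity and enough reactivity at a trisubstituted alkene flanked by two allylic oxygens; the zinc alkoxide tether, the axial 4β-silyl ether that shields the other face, the unbiased dioxolane and an excess of carbenoid should secure both. Because H-7a is already β, α attack gives the trans relationship between H-7a and the future methyl.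

Step 10
Reactants: 15 cyclopropane ketal
Product: 16 cyclopropyl ketone (C2 ketone; C3–C3a methylene bridge α; 4β-OTBS; 7α-OH; H-7a β)
Conditions: PPTS (cat.), acetone/H2O (10:1), 40 °C
Reagents that add atoms: water, O
Why: Mild acid hydrolysis of the dioxolane (acetal cleavage) proceeds through an oxocarbenium ion stabilised by the cyclopropane, while the secondary TBS ether and the tertiary alcohol survive pyridinium tosylate.

**Side-chain aldehyde**

Step 11
Reactants: 17 7,7-dimethyl-1,4-dioxaspiro[4.5]decan-8-one
Product: 18 (8R)-7,7-dimethyl-1,4-dioxaspiro[4.5]decan-8-ol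
Conditions: (S)-Me-CBS (10 mol%), BH3·SMe2 (0.7 equiv), THF, −20 °C
Reagents that add atoms: none
Why: Corey–Bakshi–Shibata reduction: the quaternary carbon is the large and the CH2 the small ketone substituent, so the (S)-oxazaborolidine should give the (R)-alcohol (later C4', oxygen to be replaced with inversion) under catalyst control.

Step 12
Reactants: 18 ketal alcohol
Product: 20 N'-[(4R)-4-hydroxy-3,3-dimethylcyclohexylidene]-2,4,6-triisopropylbenzenesulfonohydrazide, via hydroxy ketone 19 (not isolated)
Conditions: 2,4,6-triisopropylbenzenesulfonohydrazide (1.05 equiv), HCl (cat.), MeCN/H2O, rt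
Reagents that add atoms: 2,4,6-triisopropylbenzenesulfonohydrazide, CC(C)c1cc(C(C)C)c(S(=O)(=O)NN)c(C(C)C)c1
Why: Acid-catalysed ketal hydrolysis followed in the same flask by hydrazone condensation, which pulls the deketalisation to completion; the carbinol centre is not involved.

Step 13
Reactants: 20 trisylhydrazone
Product: 22 (1R)-4-(hydroxymethyl)-6,6-dimethylcyclohex-3-en-1-ol, via alkenyllithium 21 (not isolated)
Conditions: n-BuLi (3.3 equiv), THF, −78 → 0 °C; then (CH2O)n, 0 °C → rt; NH4Cl
Reagents that add atoms: formaldehyde (from paraformaldehyde), C=O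
Why: Shapiro reaction: deprotonation occurs at the α-CH2 remote from the gem-dimethyl group, loss of sulfinate and nitrogen gives the alkenyllithium at the former carbonyl carbon (C1'=C2'), and formaldehyde traps it as the primary allylic alcohol.

Step 14
Reactants: 22 allylic alcohol
Product: 23 (1R,3R,6R)-6-(hydroxymethyl)-4,4-dimethyl-7-oxabicyclo[4.1.0]heptan-3-ol
Conditions: Ti(Oi-Pr)4 (1.0 equiv), D-(−)-diethyl tartrate (1.2 equiv), t-BuOOH (2 equiv), 4 Å MS, CH2Cl2, −20 °C
Reagents that add atoms: tert-butyl hydroperoxide, CC(C)(C)OO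
Why: Sharpless asymmetric epoxidation of a primary allylic alcohol under reagent control: L-(+)-tartrate gives the 2S series of epoxy alcohols, so the D-(−)-ester should give the R-configured carbinol-bearing epoxide carbon, which places the C1' oxygen on the ring face opposite the C4' hydroxyl.

Step 15
Reactants: 23 epoxy diol
Product: 24 (1R,4R)-1-(hydroxymethyl)-3,3-dimethylcyclohexane-1,4-diol
Conditions: LiAlH4, THF, 0 → 40 °C
Reagents that add atoms: none
Why: Hydride opening of the trisubstituted epoxide (SN2) occurs at the secondary carbon C2', since the fully substituted C1' cannot be attacked, so the C1'–O bond and its configuration are retained in the tertiary alcohol.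

Step 16
Reactants: 24 triol
Product: 25 tris(triethylsilyl) ether of 24
Conditions: TESOTf (4 equiv), 2,6-lutidine, CH2Cl2, 0 °C → rt
Reagents that add atoms: triethylsilyl trifluoromethanesulfonate, CC[Si](CC)(CC)OS(=O)(=O)C(F)(F)F
Why: Silyl triflate with a hindered pyridine base silylates primary, neopentyl secondary and tertiary hydroxyls alike (exhaustive silylation).

Step 17
Reactants: 25 tris-TES ether
Product: 26 (1R,4R)-3,3-dimethyl-1,4-bis(triethylsilyloxy)cyclohexane-1-carbaldehyde
Conditions: (COCl)2, DMSO, CH2Cl2, −78 → −30 °C; Et3N, −78 °C → rt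
Reagents that add atoms: none
Why: Swern conditions cleave and oxidise a primary triethylsilyl ether directly to the aldehyde while secondary and tertiary TES ethers persist, and the α-quaternary aldehyde cannot enolise.

**Fragment union and end game**

Step 18
Reactants: 16 cyclopropyl ketone; 26 aldehyde
Product: 28 aldol adduct (16 bearing at C1β the (R)-hydroxy[(1R,4R)-3,3-dimethyl-1,4-bis(triethylsilyloxy)cyclohexyl]methyl group; C1 is R), via titanium enolate 27 (not isolated)
Conditions: LDA (2.2 equiv), THF, −78 °C; ClTi(Oi-Pr)3 (2.4 equiv), −78 → −40 °C; then 26, −78 → −30 °C; aq. NH4F/NH4Cl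
Reagents that add atoms: none
Why: Directed aldol addition of a triisopropoxytitanium enolate: the cyclopropane CH at C3 is not deprotonated, so the enolate forms only toward C1; the aldehyde should add on the β face, trans to C7 and away from the titanated C7 alkoxide, and titanium enolates of cyclic ketones favour the syn (erythro) aldol, which is the C1/C8 relationship of the target.

Step 19
Reactants: 28 aldol adduct
Product: 29 3aα-methyl trans-hydrindan-2-one (28 with the cyclopropane opened to the angular methyl)
Conditions: Li (6 equiv), NH3(l)/THF, t-BuOH (1 equiv), −78 °C, 15 min; isoprene, then NH4Cl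
Reagents that add atoms: none
Why: Dissolving-metal reduction of a conjugated cyclopropyl ketone: the ketyl cleaves the external C3–CH2 bond, the one that overlaps with the carbonyl π system in a bicyclo[3.1.0]hexan-2-one, giving the C2=C3 enolate and after protonation the methyl group with C3a unchanged; silyl ethers and alkoxides are inert.

Step 20
Reactants: 29 β-hydroxy ketone
Product: 31 2β,8-syn diol, via boron chelate 30 (not isolated)
Conditions: Et2BOMe (1.2 equiv), THF/MeOH (4:1), −78 °C; NaBH4; AcOH, then MeOH evaporation (×3)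
Reagents that add atoms: none
Why: Narasaka–Prasad reduction: the boron chelate between the C8 oxygen and the C2 carbonyl lies on the β face of the cyclopentanone, so external hydride should add from the α face and give the 2β-hydroxyl, the 1,3-syn diol of the target.

Step 21
Reactants: 31 diol
Product: 32 C2 allyl carbonate of 31
Conditions: allyl chloroformate (1.3 equiv), pyridine, CH2Cl2, −20 → 0 °C
Reagents that add atoms: allyl chloroformate, C=CCOC(=O)Cl
Why: Carbonate formation (acylation) should be selective for the ring secondary hydroxyl at C2, because the C8 hydroxyl is flanked by the quaternary C1' and by C1, and tertiary alcohols do not react under these conditions.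

Step 22
Reactants: 32 allyl carbonate
Product: 33 C8 acetate of 32
Conditions: Ac2O (5 equiv), DMAP (1 equiv), pyridine, 40 °C
Reagents that add atoms: acetic anhydride, CC(=O)OC(C)=O
Why: DMAP-catalysed acetylation of the only remaining secondary hydroxyl; the tertiary C7 alcohol is too hindered to acylate.

Step 23
Reactants: 33 acetate
Product: 34 desilylated tetraol (4β-OH and 4'R-OH both axial; free C7 and C1' tertiary hydroxyls; C8 acetate; C2 allyl carbonate)
Conditions: HF (48% aq.)/MeCN (1:9), 0 °C → rt
Reagents that add atoms: none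
Why: Acidic fluoride cleavage of the two TES ethers and the TBS ether (desilylation); acetate, allyl carbonate and tertiary alcohols are stable to it.

Step 24
Reactants: 34 tetraol
Product: 35 dibromide (C2 allyl carbonate of the target)
Conditions: CBr4 (6 equiv), PPh3 (6 equiv), pyridine (2 equiv), toluene, 0 → 60 °C
Reagents that add atoms: carbon tetrabromide, BrC(Br)(Br)Br
Why: Appel reaction: bromide displaces the two axial oxyphosphonium groups by SN2 with inversion and so should give the equatorial bromides at C4 (S) and C4' (S), as is known for axial alcohols beside a quaternary carbon; the tertiary alcohols are too hindered to be activated.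

Step 25
Reactants: 35 allyl carbonate
Product: 36 target CNP0166243.1
Conditions: Pd(PPh3)4 (5 mol%), morpholine (5 equiv), THF, rt
Reagents that add atoms: none
Why: Tsuji–Trost deallylation: the π-allyl palladium complex is captured by morpholine and the carbonic half ester loses CO2, under near-neutral conditions that leave the acetate and both secondary bromides alone.

**Compound list**

1 | (R)-linalool, (3R)-3,7-dimethylocta-1,6-dien-3-ol | C=C[C@](C)(O)CCC=C(C)C | starting material
2 | (3R)-5-(3,3-dimethyl-1,2,4-trioxolan-5-yl)-3-methylpent-1-en-3-ol (ozonide) | C=C[C@](C)(O)CCC1OOC(C)(C)O1 | intermediate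
3 | (5R)-5-ethenyl-5-methyloxolan-2-ol (lactol, both anomers) | C=C[C@@]1(C)CCC(O)O1 | intermediate
4 | ethynyl(trimethyl)silane | C#C[Si](C)(C)C | starting material
5 | (3R,6RS)-3-methyl-8-(trimethylsilyl)oct-1-en-7-yne-3,6-diol | C=C[C@](C)(O)CCC(O)C#C[Si](C)(C)C | intermediate
6 | (6R)-6-hydroxy-6-methyl-1-(trimethylsilyl)oct-7-en-1-yn-3-one | C=C[C@](C)(O)CCC(=O)C#C[Si](C)(C)C | intermediate
7 | (3R,6R)-3-methyl-8-(trimethylsilyl)oct-1-en-7-yne-3,6-diol | C=C[C@](C)(O)CC[C@@H](O)C#C[Si](C)(C)C | intermediate
8 | (3R,6R)-3-methyloct-1-en-7-yne-3,6-diol | C=C[C@](C)(O)CC[C@@H](O)C#C | intermediate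
9 | (3R,6R)-6-[tert-butyl(dimethyl)silyl]oxy-3-methyloct-1-en-7-yn-3-ol | C=C[C@](C)(O)CC[C@@H](O[Si](C)(C)C(C)(C)C)C#C | intermediate
10 | (4R,7R,7aS)-4-[tert-butyl(dimethyl)silyl]oxy-7-hydroxy-7-methyl-1,4,5,6,7,7a-hexahydro-2H-inden-2-one (4β-OTBS, 7α-OH, 7β-CH3, 7aβ-H) | C1C(=O)C=C2[C@H](O[Si](C)(C)C(C)(C)C)CC[C@@](C)(O)[C@@H]12 | intermediate
11 | C2 ethylene ketal of 10 with the C7 hydroxyl as trimethylsilyl ether | C1C2(OCCO2)C=C3[C@H](O[Si](C)(C)C(C)(C)C)CC[C@@](C)(O[Si](C)(C)C)[C@@H]13 | intermediate
12 | key-step precursor: C2 ethylene ketal of 10 (C3=C3a alkene, 4β-OTBS, free 7α-OH, 7aβ-H) | C1C2(OCCO2)C=C3[C@H](O[Si](C)(C)C(C)(C)C)CC[C@@](C)(O)[C@@H]13 | intermediate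
13 | diiodomethane | ICI | starting material
14 | iodomethylzinc C7-alkoxide of 12 | C1C2(OCCO2)C=C3[C@H](O[Si](C)(C)C(C)(C)C)CC[C@@](C)(O[Zn]CI)[C@@H]13 | intermediate
15 | key-step product: 12 with a CH2 bridge across C3–C3a on the α face (cyclopropane-fused hydrindane ketal) | C1C4(OCCO4)[C@@H]3[C@]2(C3)[C@H](O[Si](C)(C)C(C)(C)C)CC[C@@](C)(O)[C@@H]12 | intermediate
16 | cyclopropyl ketone: C2 ketone of 15 (3α,3aα-methylene bridge, 4β-OTBS, 7α-OH, 7β-CH3, 7aβ-H) | C1C(=O)[C@@H]3[C@]2(C3)[C@H](O[Si](C)(C)C(C)(C)C)CC[C@@](C)(O)[C@@H]12 | intermediate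
17 | 7,7-dimethyl-1,4-dioxaspiro[4.5]decan-8-one | O=C1CCC2(OCCO2)CC1(C)C | starting material
18 | (8R)-7,7-dimethyl-1,4-dioxaspiro[4.5]decan-8-ol | O1CCOC12CC[C@@H](O)C(C)(C)C2 | intermediate
19 | (4R)-4-hydroxy-3,3-dimethylcyclohexan-1-one | O=C1CC[C@@H](O)C(C)(C)C1 | intermediate
20 | N'-[(4R)-4-hydroxy-3,3-dimethylcyclohexylidene]-2,4,6-triisopropylbenzenesulfonohydrazide | CC(C)c1cc(C(C)C)c(S(=O)(=O)NN=C2CC[C@@H](O)C(C)(C)C2)c(C(C)C)c1 | intermediate
21 | [(4R)-4-(lithiooxy)-5,5-dimethylcyclohex-1-en-1-yl]lithium | [Li]C1=CC[C@@H](O[Li])C(C)(C)C1 | intermediate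
22 | (1R)-4-(hydroxymethyl)-6,6-dimethylcyclohex-3-en-1-ol | OCC1=CC[C@@H](O)C(C)(C)C1 | intermediate
23 | (1R,3R,6R)-6-(hydroxymethyl)-4,4-dimethyl-7-oxabicyclo[4.1.0]heptan-3-ol (epoxide oxygen trans to the ring hydroxyl) | OC[C@@]12O[C@@H]1C[C@@H](O)C(C)(C)C2 | intermediate
24 | (1R,4R)-1-(hydroxymethyl)-3,3-dimethylcyclohexane-1,4-diol | OC[C@@]1(O)CC[C@@H](O)C(C)(C)C1 | intermediate
25 | tris(triethylsilyl) ether of 24 | CC[Si](CC)(CC)OC[C@@]1(O[Si](CC)(CC)CC)CC[C@@H](O[Si](CC)(CC)CC)C(C)(C)C1 | intermediate
26 | (1R,4R)-3,3-dimethyl-1,4-bis(triethylsilyloxy)cyclohexane-1-carbaldehyde | O=C[C@@]1(O[Si](CC)(CC)CC)CC[C@@H](O[Si](CC)(CC)CC)C(C)(C)C1 | intermediate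
27 | bis(triisopropoxytitanium) derivative of 16 (C1=C2 enolate and C7 alkoxide) | C1=C(O[Ti](OC(C)C)(OC(C)C)OC(C)C)[C@@H]3[C@]2(C3)[C@H](O[Si](C)(C)C(C)(C)C)CC[C@@](C)(O[Ti](OC(C)C)(OC(C)C)OC(C)C)[C@@H]12 | intermediate
28 | aldol adduct: 16 with the (R)-hydroxy[(1R,4R)-3,3-dimethyl-1,4-bis(triethylsilyloxy)cyclohexyl]methyl group at C1β (1R) | O[C@H]([C@@H]1C(=O)[C@@H]3[C@]2(C3)[C@H](O[Si](C)(C)C(C)(C)C)CC[C@@](C)(O)[C@@H]12)[C@@]1(O[Si](CC)(CC)CC)CC[C@@H](O[Si](CC)(CC)CC)C(C)(C)C1 | intermediate
29 | 28 with the cyclopropane opened: 3aα-methyl trans-hydrindan-2-one (C8 hydroxyl free) | O[C@H]([C@@H]1C(=O)C[C@]2(C)[C@H](O[Si](C)(C)C(C)(C)C)CC[C@@](C)(O)[C@@H]12)[C@@]1(O[Si](CC)(CC)CC)CC[C@@H](O[Si](CC)(CC)CC)C(C)(C)C1 | intermediate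
30 | O8-diethylboryl derivative (boron chelate) of 29 | CCB(CC)O[C@H]([C@@H]1C(=O)C[C@]2(C)[C@H](O[Si](C)(C)C(C)(C)C)CC[C@@](C)(O)[C@@H]12)[C@@]1(O[Si](CC)(CC)CC)CC[C@@H](O[Si](CC)(CC)CC)C(C)(C)C1 | intermediate
31 | 2β,8-syn diol (2R) from 29 | O[C@H]([C@@H]1[C@H](O)C[C@]2(C)[C@H](O[Si](C)(C)C(C)(C)C)CC[C@@](C)(O)[C@@H]12)[C@@]1(O[Si](CC)(CC)CC)CC[C@@H](O[Si](CC)(CC)CC)C(C)(C)C1 | intermediate
32 | C2 allyl carbonate of 31 | O[C@H]([C@@H]1[C@H](OC(=O)OCC=C)C[C@]2(C)[C@H](O[Si](C)(C)C(C)(C)C)CC[C@@](C)(O)[C@@H]12)[C@@]1(O[Si](CC)(CC)CC)CC[C@@H](O[Si](CC)(CC)CC)C(C)(C)C1 | intermediate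
33 | C8 acetate of 32 | CC(=O)O[C@H]([C@@H]1[C@H](OC(=O)OCC=C)C[C@]2(C)[C@H](O[Si](C)(C)C(C)(C)C)CC[C@@](C)(O)[C@@H]12)[C@@]1(O[Si](CC)(CC)CC)CC[C@@H](O[Si](CC)(CC)CC)C(C)(C)C1 | intermediate
34 | desilylated 33 (4β-OH, 4'R-OH, C7 and C1' tertiary OH free) | CC(=O)O[C@H]([C@@H]1[C@H](OC(=O)OCC=C)C[C@]2(C)[C@H](O)CC[C@@](C)(O)[C@@H]12)[C@@]1(O)CC[C@@H](O)C(C)(C)C1 | intermediate
35 | C2 allyl carbonate of the target (4α-Br, 4'S-Br) | CC(=O)O[C@H]([C@@H]1[C@H](OC(=O)OCC=C)C[C@]2(C)[C@@H](Br)CC[C@@](C)(O)[C@@H]12)[C@@]1(O)CC[C@H](Br)C(C)(C)C1 | intermediate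
36 | CNP0166243.1: (R)-[(1R,4S)-4-bromo-1-hydroxy-3,3-dimethylcyclohexyl][(1S,2R,3aS,4S,7R,7aS)-4-bromo-2,7-dihydroxy-3a,7-dimethyloctahydro-1H-inden-1-yl]methyl acetate | CC(=O)O[C@H]([C@@H]1[C@H](O)C[C@]2(C)[C@@H](Br)CC[C@@](C)(O)[C@@H]12)[C@@]1(O)CC[C@H](Br)C(C)(C)C1 | target

**Step count**

Total: 25 steps. Longest linear sequence: 18 steps (steps 1–10 and 18–25, from linalool). The side-chain aldehyde takes 7 steps (11–17).

**Steps most likely to fail**

1. Step 9 (methylene delivery). The alkene is flanked by two allylic oxygens and the director is a hindered tertiary alkoxide, so transfer may be slow or may lose facial selectivity. Fallback: nucleophilic in place of electrophilic cyclopropanation. It sets out from enone 10 and comes back at cyclopropyl ketone 16. Dimethylsulfoxonium methylide (Me3S(O)I, NaH, DMSO, rt; Corey–Chaykovsky reaction) adds to C3a of the enone and closes the ring at C3. The axial 4β-silyl ether blocks the β face, so the CH2 should again arrive on the α face. No new compound lies on this way, and steps 8–10 are skipped.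

2. Step 24 (double bromide substitution). Both centres are secondary and next to a quaternary carbon, so elimination or a 1,2-methyl shift may outrun substitution, and the tertiary alcohols may dehydrate at the temperature needed. Fallback: separate activation from displacement. It sets out from tetraol 34 and comes back at dibromide 35. Tf2O (2.2 equiv) and pyridine in CH2Cl2 at −40 °C should give the C4,C4'-bis(trifluoromethanesulfonate) F1. Bu4NBr in toluene at 0 °C → rt then displaces both sulfonates by SN2 with inversion.

3. Step 18 (aldol union). The α-quaternary aldehyde may add slowly, the adduct may revert, or the syn selectivity at C8 may be poor. Fallback: Lewis-acid Mukaiyama aldol through an open transition state. It sets out from ketone 16 and comes back at aldol 28. TMSOTf and Et3N in CH2Cl2 at 0 °C should give the silyl enol ether F2 (C7–OH is silylated as well; only C1 can be enolised). BF3·OEt2 with aldehyde 26 in CH2Cl2 at −78 °C, followed by an aqueous work-up that cleaves both O–SiMe3 bonds, gives 28. Attack trans to C7 and the antiperiplanar arrangement of a cyclic enol silane should again favour the 1β,8-syn adduct.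

**Further compounds**

F0 | step 9 | none | none
F1 | step 24 | C4,C4'-bis(trifluoromethanesulfonate) of 34 | CC(=O)O[C@H]([C@@H]1[C@H](OC(=O)OCC=C)C[C@]2(C)[C@H](OS(=O)(=O)C(F)(F)F)CC[C@@](C)(O)[C@@H]12)[C@@]1(O)CC[C@@H](OS(=O)(=O)C(F)(F)F)C(C)(C)C1
F2 | step 18 | C1=C2 trimethylsilyl enol ether of 16 with the C7 hydroxyl as trimethylsilyl ether | C1=C(O[Si](C)(C)C)[C@@H]3[C@]2(C3)[C@H](O[Si](C)(C)C(C)(C)C)CC[C@@](C)(O[Si](C)(C)C)[C@@H]12
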